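Its constants were chosen freely, and the outcome is calculated.

The constants are given at 37 °C, so they stand as printed for red and had to be moved for the other flasks.

    free enzyme → unfolded enzyme (k1 = 2.1 × 10⁻⁶ min⁻¹, Ea1 = 251 kJ mol⁻¹)
    starting material + free enzyme ⇌ starting complex (K2 = 47 L mol⁻¹, k2 = 1000 L mol⁻¹ min⁻¹, Ea2 = 54.0 kJ mol⁻¹, ΔH2 = −75.0 kJ mol⁻¹)
    second substrate + starting complex ⇌ ternary complex (K3 = 46 L mol⁻¹, k3 = 1100 L mol⁻¹ min⁻¹, Ea3 = 55.0 kJ mol⁻¹, ΔH3 = −32.0 kJ mol⁻¹)
    ternary complex → free enzyme + product (k4 = 0.43 min⁻¹, Ea4 = 91.0 kJ mol⁻¹)
    crystals ⇌ product, rate k5*(cs5 - [product]) while solid is left; crystals form when [product] > cs5 (cs5 = 1.3 mM, k5 = 0.029 min⁻¹)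
    (constants at 37 °C)

all flasks: starting material 0.024 M; second substrate 0.0288 M; free enzyme 12 µM; time 30 h

| flask | temperature |
|---|---|
| red | 37 °C |
| amber | 22 °C |
| teal | 7 °C |
| grey | 52 °C |

- for product the crystals are counted in
- as a solid, counted per litre of solution: crystals
- all constants are for 37 °C and move with temperature by the activation energies and enthalpies

- the flask that comes out highest in amount of product, in percent of the starting material charged, or "all alike" when all lie within 1.5 percentage points (red / amber / teal / grey / all alike)
- product at the end, in percent of the starting material charged, red
- product at the end, in percent of the starting material charged, amber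
- product at the end, in percent of the starting material charged, teal
- product at the end, in percent of the starting material charged, grey

I counted everything as fractions of the charge, and my first question was which step sets the pace. In red, ternary complex falls back at 23.9 min⁻¹ but goes on to product at 0.43 min⁻¹, so it returns 55.6 times as often as it reacts. I therefore treated binding as an equilibrium and the last step as the rate-limiting step.

The second question was what heat does to that step and to binding. In grey the binding constants fall to 12.3 L mol⁻¹ and 26.0 L mol⁻¹, and the ternary share, the fraction of the enzyme standing as ternary complex at the full charges, falls to 14.5 %. The last step, however, rises to 2.19 min⁻¹. Multiplying the share by that constant, by the enzyme charge over the starting material charge and by the time gave 28.7 %, my turnover allowance: the part of the charge turned if the share held to the end. For red, with a share of 41.3 %, the allowance was 16.0 %, which is less than grey's.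

The third question was how large the corrections are. In grey, unfolding at 1.87 × 10⁻⁴ min⁻¹ acts on the free part of the enzyme and takes 22.2 % by the end, so I took off half of that as the average loss. This gave 25.5 %. Reading the share at mid-run substrate levels then gave 21.1 %. The same mid-run correction took red to 15.0 %.

Teal could not catch up with grey: the last step in teal is slower than in grey by a factor of 220, while the share in teal can stand above grey's by a factor of at most 6.90, which leaves teal at most 0.884 %. I reckoned no figure for amber, and I stopped there with grey ahead of red.

The forecast named grey, with red 15 % (13.5 % to 16.5 %), amber 4.3 % (3.9 % to 4.8 %), teal 0.73 % (0.62 % to 0.85 %) and grey 21.5 % (18.5 % to 24.5 %), on the ground of “leaving the hottest flask fastest”. My grey figure stood a little below its value.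

The run put grey highest: red 14.7 %, amber 4.26 %, teal 0.727 %, grey 21.2 %.

The forecast held, though free enzyme at 8.78 µM or 15.5 µM moved the grey answer by 5 points, past either end of the forecast's range for grey. The main reason grey stood at 21.2 % at the end was the return of ternary complex to second substrate and starting complex: with that return struck out, grey reached 95.1 %. With its share set to one, grey's allowance reads 198 %, above the whole charge. In teal, I multiplied the ceiling of 0.884 % by the ternary share read there, 82.2 %, which gave 0.727 %, and teal read 0.727 %.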